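The data come from a simulation from invented constants; scatter was added.

3 questions stood for this flask: what had stopped it by the end, and how much target and how much isomer of the product stood then.

- theta: solid substrate 0.075 M; run made earlier
- flask: solid substrate 0.050 M; time 8.0 d

- theta (time / h: target / %, isomer of the product / %, solid substrate / %): 3.00: 2.3, 5.2, 68.1; 8.00: 13.0, 17.6, 19.9; 15.0: 40.0, 30.2, 0; 40.0: 65.5, 32.5, 0.4

(readings scatter by 0.5 percentage points)

- as a solid, counted per litre of solution: solid substrate
- at the start none of the solid substrate is in solution
- in a conversion other conformer counts as not yet reacted
- what has only dissolved of solid substrate counts as not reacted
- the reaction counts as stopped when no species that holds the solid substrate changes by six tenths of a point or more over the second half of the time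

- at 8.0 d, what has stopped the reaction, if anything has (for what has run out or reacted, a solid counts together with what of it has only dissolved; other conformer counts as not reacted) (it is still moving / all of the solid substrate has reacted / forward and back rates have come level)
- the target standing at 8.0 d, as a percentage of the solid substrate charged
- the isomer of the product standing at 8.0 d, as a percentage of the solid substrate charged

1. At 40.0 h in the theta run, the rest, meaning what stood outside the two products, was 2 percentage points. I therefore treated the large part as read and reckoned the rest as a correction.

2. My first way was the end share, the target as a fraction of target plus isomer of the product at the last reading: 66.8%. In the theta run this share had climbed from 30.7% at 3.00 h, so I took it as the reading at 40.0 h and not as a split that held through the run. It gave the rest the same split as the products already made.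

3. My second way gave the rest the split of the last stretch, 91.7% target, which put the target at 67.3%.

4. The two ways share the reading at 40.0 h, so they tested nothing but the correction, and they parted by 0.5 points. The second cheated, because its isomer gain of 2.3 points was a difference of readings with a scatter of 0.71 points, a large fraction of itself. I committed to 66.8% of the charge as target, though the share was read at one charge.

5. The rest fell with a half-life of about 6.41 h as read, far shorter than the flask's 8.0 d, so I expected no movement at the end.

6. The forecast said all of the solid substrate has reacted, with 67.2% of target (62% to 72%) and 32.8% of isomer of the product (28% to 37.5%): “the lower charge only shortens the dissolution period and leaves the split near 67:33”.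

7. The flask gave 66.7% of target and 33.3% of isomer of the product, and its end state was: all of the solid substrate has reacted, with 0% of the charge still there.

    starting material ⇌ other conformer, settled at all times (K = 5.80)
    starting material → target (k = 0.0530 h⁻¹)
    other conformer → isomer of the product (k = 0.140 h⁻¹)
    target ⇌ isomer of the product (K = 0.500, k = 0.160 h⁻¹)
    solid substrate ⇌ starting material, rate k5*(cs5 - [starting material]) while solid is left; crystals form when [starting material] > cs5 (solubility = 45.0 mM, k = 0.180 h⁻¹)

Target and isomer of the product relaxed with a half-life of 0.0602 d, which is short against 8.0 d. The end share 66.8% stood 0.10 points from the flask's target, and the equilibrium constant of that step puts the target's share of the pair at 66.7%. In the neighbour flask with 0.030 M of solid substrate, the same share of 66.8% met a target of 66.7% at 8.00 d.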